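**Echinoclathrine B by anodic benzoxazole closure: synthesis proposal**

Compound numbers used throughout: 1 aminophenylboronic ester, 2 bromopicoline, 3 aminobiaryl, 4 bromo acid, 5 acid chloride, 6 anilide, 7 benzoxazole, 8 bromo amidophenol, 9 target.

## Analysis of the target

Echinoclathrine B, compound 9, is an achiral biaryl. Ring A is a benzene with three contiguous substituents: a hydroxyl at C1, an acylated nitrogen at C2 and a 2-methylpyridin-4-yl group (ring B) at C3; C4 to C6 are unsubstituted. The nitrogen carries a saturated tridecanoyl chain whose far end, C13, is an S-acetyl thioester. There is no stereocentre and no defined double bond, and the biaryl axis rotates freely, so the problem is one of regiochemistry and of the order in which functional groups appear. The sensitive groups are the thioester (base, nucleophiles, oxidants, acyl transfer), the electron-rich 2-amidophenol (oxidation, cyclodehydration) and the basic pyridine (binds metals, can be alkylated by an electrophilic chain end). The difficulty is that the C2 nitrogen is flanked on both sides, so acylation or cross-coupling on the fully substituted ring is hindered, and a protected phenol would have to be released late next to the thioester. The strategy rests on one feature: the C1 hydroxyl and the C2 amide are together the hydrolysed form of a 2-alkyl-1,3-benzoxazole, and C1 is the only carbon ortho to nitrogen that ring B does not occupy, so the amide oxygen of a hydroxyl-free anilide can itself become the phenol oxygen.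

## Retrosynthetic reasoning

**C13–S bond (9 to 8).** The thioester is cut first. It would not pass an anodic oxidation and is at risk in warm aqueous acid, so sulfur should enter last. The precursor is bromide 8, and the forward step is a simple substitution by an S-acetyl nucleophile that must leave the free phenol, the amide and ring B alone.

**Amidophenol to benzoxazole (8 to 7).** The C1 oxygen is reconnected to the amide carbon, which turns the amidophenol into benzoxazole 7. This is the reverse of a hydrolysis. It masks the phenol without a protecting group and ties the oxygen to an atom already in the molecule. The forward reaction has to hydrolyse the oxazole at its C2 carbon and stop at the anilide 8.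

**Ring A C1–O bond (7 to 6), the key disconnection.** Cutting the bond between the oxazole oxygen and C1 leaves anilide 6, which has only one ortho substituent. Cutting elsewhere on the oxygenated ring (the C2–N bond or the biaryl bond) would mean working at a position flanked by two substituents. Here the oxygen costs no reagent and no protecting group, and its position is fixed because C1 is the only free ortho carbon. The forward reaction must oxidise the amide selectively, close carbon–oxygen and not carbon–nitrogen, and spare ring B and the bromide.

**Amide bond (6 to 3 and 5; 5 from 4).** The anilide 6 is cut at the N–acyl bond into aminobiaryl 3 and acid chloride 5, made from acid 4. At this stage the aniline has a single ortho substituent and still acylates readily. The chain is carried as a primary bromide because that group is inert to the anode and to dilute acid and is the handle for sulfur at the end.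

**Biaryl bond (3 to 1 and 2).** The bond between ring A C3 and ring B C4 is cut last. Both halves, 1 and 2, are catalogue compounds, the pyridyl bromide 2 is activated for oxidative addition, and no oxygen substituent crowds the coupling site yet.

## Alternatives that were turned down

Alternative 1: aryne three-component coupling.
- Disconnection: the bond from ring A C3 to ring B and the ring A C2–N bond are cut together, which traces ring A to 3-fluoroanisole A2.
- Forward key step: A2 is metalated between fluorine and methoxy with an alkyllithium and warmed to the aryne. The Grignard reagent (2-methylpyridin-4-yl)magnesium bromide A3 adds at the aryne carbon remote from methoxy. The arylmagnesium left ortho to methoxy is quenched with a sulfonyl azide to give 4-(2-azido-3-methoxyphenyl)-2-methylpyridine A1.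
- For: two of the three ring A bonds form in one flask from the cheap arene A2, the regiochemistry follows the well-understood inductive bias of a 3-alkoxy aryne, and the azide of A1 is a clean amine precursor.
- Against: A3 carries an acidic picolyl methyl and must coexist with strongly basic aryl anions, so proton transfer competes with addition. Azide transfer to a 2,6-disubstituted arylmagnesium passes through a triazene salt that does not always fragment cleanly. The amine obtained from A1 is hindered on both sides at the acylation stage. The phenol of A1 is a methyl ether that needs a strong Lewis acid late, which forces the thioester to the very end.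
- Comparison: the step count from A2 is about the same as here, and this route is stronger on convergence at the key step. The chosen route instead acylates an aniline with one ortho substituent, never protects the phenol, and leaves recoverable anilide 6 if its key step fails.

Alternative 2: pyranone–ynamide cycloaddition.
- Disconnection: ring A itself is taken apart at C1–C2 and C3–C4, back to the tethered precursor 2-oxo-2H-pyran-3-yl N-(4-methoxybenzyl)-N-[(2-methylpyridin-4-yl)ethynyl]carbamate A5.
- Forward key step: heating A5 lets the ynamide add across C3 and C6 of the pyranone. Decarboxylative cycloreversion then aromatises the adduct to 3-(4-methoxybenzyl)-4-(2-methylpyridin-4-yl)-1,3-benzoxazol-2(3H)-one A4, so that the benzene ring and the oxazolone ring of A4 close in the same operation.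
- For: all three substituents of A4 are placed by connectivity, the step is thermal and reagent-free, and the oxazolone of A4 ties O and N of ring A in a five-membered ring, the same logic as the chosen route.
- Against: ring A is an ordinary benzene that can be bought. A5 needs a hydroxypyranone, an alkynyl halide of the pyridine half, and N-alkynylation of an aryl-type carbamate that is itself an acylating agent. From A4 onwards, the benzyl group must be removed from an electron-poor nitrogen and the cyclic carbamate opened under forcing base, and the chain is then attached to a doubly flanked aniline. This comes to at least eight steps.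
- Comparison: this route is stronger on the predictability of its key step, since the pericyclic reaction that leads to A4 is untroubled by a pyridine. The chosen route is much shorter and delivers the acyl chain already on nitrogen.

Alternative 3: Curtius isocyanate captured by a chain Grignard reagent.
- Disconnection: the ring A C2–N bond (aryl migration) and the bond from the amide carbonyl to the chain.
- Forward key step: thermolysis of 2-methoxy-6-(2-methylpyridin-4-yl)benzoyl azide A7 gives the aryl isocyanate, which is captured in the same flask by dodec-11-en-1-ylmagnesium bromide A8 to give N-[2-methoxy-6-(2-methylpyridin-4-yl)phenyl]tridec-12-enamide A6.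
- For: the hindered anilide A6 is made by carbon attack on an unhindered isocyanate carbon. The terminal alkene of A6 cannot alkylate the pyridine, and radical addition of a thioacid to A6 would place sulfur at C13 in one step.
- Against: A7 comes from a 2,6-disubstituted benzoic acid whose own assembly needs a hindered coupling and hydrolysis of a hindered ester. A8 can deprotonate the picolyl methyl or add to ring B. The phenol of A6 is again a methyl ether to be cleaved late beside an alkene or a thioester. The route runs to seven or eight steps.
- Comparison: this route is stronger on the compatibility of the chain end with the pyridine, since A6 has no electrophilic terminus whereas the bromides 6 to 8 must be handled cold or as salts. The chosen route offers fewer steps, no phenol protection, and an acylation that meets no hindrance.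

Key step: step 4

Assumption: 13-bromotridecanoic acid 4 is taken as a catalogue ω-bromo acid; pyridinium salts that form with acid in steps 4 and 5 are protonation states of the numbered compounds and are returned to the free bases on work-up.

## Route

Step 1
Reactants: 1 2-(4,4,5,5-tetramethyl-1,3,2-dioxaborolan-2-yl)aniline; 2 4-bromo-2-methylpyridine
Product: 3 2-(2-methylpyridin-4-yl)aniline
Conditions: Pd(PPh3)4 (3 mol %), K2CO3 (2.5 equiv), 1,4-dioxane/H2O (4:1), 90 °C
Reagents that add atoms: none
Why: Suzuki–Miyaura coupling; the 4-bromopyridine adds readily to zerovalent palladium, the boronate has no second ortho substituent, and a free aniline is tolerated under aqueous carbonate.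

Step 2
Reactants: 4 13-bromotridecanoic acid
Product: 5 13-bromotridecanoyl chloride
Conditions: (COCl)2 (1.3 equiv), DMF (cat.), CH2Cl2, 0 °C to rt; evaporate, use crude
Reagents that add atoms: oxalyl chloride, ClC(=O)C(=O)Cl
Why: Acid chloride formation through the Vilsmeier-type chloroiminium catalyst; the by-products are gases and the primary bromide is untouched.

Step 3
Reactants: 3 2-(2-methylpyridin-4-yl)aniline; 5 13-bromotridecanoyl chloride (1.1 equiv)
Product: 6 13-bromo-N-[2-(2-methylpyridin-4-yl)phenyl]tridecanamide
Conditions: CH2Cl2/sat. aq. NaHCO3 (1:1), 0 °C to rt
Reagents that add atoms: none
Why: Schotten–Baumann N-acylation of an aniline with one ortho substituent; acylation at the ring B nitrogen is reversible and only relays the acyl group. From here on 6, 7 and 8 contain both a pyridine and a primary bromide and should be kept cold and dilute or as salts to prevent intermolecular N-alkylation.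

Step 4
Reactants: 6 13-bromo-N-[2-(2-methylpyridin-4-yl)phenyl]tridecanamide
Product: 7 2-(12-bromododecyl)-4-(2-methylpyridin-4-yl)-1,3-benzoxazole
Conditions: C(graphite) anode, Pt cathode, undivided cell, constant current (ca. 5 mA cm−2, 2.2–2.5 F mol−1), MeSO3H (1.05 equiv), NBu4PF6 (0.05 M), dry (CF3)2CHOH, 25 °C; then aq. NaHCO3
Reagents that add atoms: none
Why: Anodic one-electron oxidation of the anilide and loss of the N–H proton give an N-aryl amidyl radical with spin shared by nitrogen, the carbonyl oxygen and ring A; the oxygen terminus bonds to C1, the only unsubstituted carbon ortho to nitrogen, and a second electron transfer with loss of the C1 proton restores aromaticity while protons are discharged as H2 at the platinum cathode. The closest known reaction type is the reagent-free anodic dehydrogenative cyclisation of N-aryl amides to 2-substituted benzoxazoles in hexafluoroisopropanol, a solvent that stabilises radical and cationic intermediates and does not add to them. The oxazole ring closes in a five-membered, formally 5-endo-trig mode onto the C1=C2 bond of ring A, which is feasible because O, the amide carbon, N, C2 and C1 form one planar conjugated oxa-aza-pentadienyl system, so the closure resembles an electrocyclisation more than a Baldwin-type radical addition. No stereocentre is formed. Three selectivities are needed: C–O closure on ring A instead of C–N closure onto C3 or C5 of ring B (the carbazole-type path open to 2-amidobiaryls whose second ring is an electron-richer carbocycle), ring closure instead of intermolecular coupling at the free C5 para to nitrogen, and cyclisation instead of 1,5-hydrogen transfer from C4 of the chain. The first is secured by electrolysing the methanesulfonate salt, since a pyridinium ring is too electron-poor to accept the electrophilic amidyl nitrogen and has no lone pair left to trap the oxidised arene; the second by dilution and by the Z-anilide conformation that holds the carbonyl oxygen beside C1–H; the third by the π-character of an N-aryl amidyl radical, which abstracts hydrogen slowly. The primary bromide lies outside the anodic window and is not reduced at platinum while protons are available; a thioester would not pass this step, which is why sulfur enters later.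

Step 5
Reactants: 7 2-(12-bromododecyl)-4-(2-methylpyridin-4-yl)-1,3-benzoxazole
Product: 8 13-bromo-N-[2-hydroxy-6-(2-methylpyridin-4-yl)phenyl]tridecanamide
Conditions: 0.5 M aq. H2SO4/1,4-dioxane (1:2), 50 °C; then aq. NaHCO3 to pH 7
Reagents that add atoms: water, O
Why: Acid-catalysed hydrolytic ring opening of a 2-alkylbenzoxazole: water adds to the oxazole carbon of the N-protonated ring and the tetrahedral intermediate collapses with cleavage of the bond to the ring oxygen, giving the anilide directly (any O-acyl ammonium isomer would converge on it by O-to-N acyl shift on neutralisation). The anilide is far slower to hydrolyse than the amidine-like oxazole, and a non-nucleophilic acid is used so that no halide exchange can occur at C13.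

Step 6
Reactants: 8 13-bromo-N-[2-hydroxy-6-(2-methylpyridin-4-yl)phenyl]tridecanamide
Product: 9 echinoclathrine B (S-{13-[2-hydroxy-6-(2-methylpyridin-4-yl)anilino]-13-oxotridecyl} ethanethioate)
Conditions: KSC(O)CH3 (1.3 equiv), DMF, rt, argon
Reagents that add atoms: potassium thioacetate KSC(O)CH3, CC(=O)[S-].[K+]
Why: SN2 displacement of the primary bromide by the soft, weakly basic thioacetate anion; the phenol is not deprotonated, so O-alkylation is not expected, and the ring B nitrogen, flanked by its methyl group, is a far poorer nucleophile at room temperature.

## Compound list

1 | 2-(4,4,5,5-tetramethyl-1,3,2-dioxaborolan-2-yl)aniline | Nc1ccccc1B1OC(C)(C)C(C)(C)O1 | starting material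
2 | 4-bromo-2-methylpyridine | Cc1cc(Br)ccn1 | starting material
3 | 2-(2-methylpyridin-4-yl)aniline | Cc1cc(-c2ccccc2N)ccn1 | intermediate
4 | 13-bromotridecanoic acid | OC(=O)CCCCCCCCCCCCBr | starting material
5 | 13-bromotridecanoyl chloride | ClC(=O)CCCCCCCCCCCCBr | intermediate
6 | 13-bromo-N-[2-(2-methylpyridin-4-yl)phenyl]tridecanamide | Cc1cc(-c2ccccc2NC(=O)CCCCCCCCCCCCBr)ccn1 | intermediate
7 | 2-(12-bromododecyl)-4-(2-methylpyridin-4-yl)-1,3-benzoxazole | Cc1cc(-c2cccc3oc(CCCCCCCCCCCCBr)nc23)ccn1 | intermediate
8 | 13-bromo-N-[2-hydroxy-6-(2-methylpyridin-4-yl)phenyl]tridecanamide | Cc1cc(-c2cccc(O)c2NC(=O)CCCCCCCCCCCCBr)ccn1 | intermediate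
9 | echinoclathrine B (S-{13-[2-hydroxy-6-(2-methylpyridin-4-yl)anilino]-13-oxotridecyl} ethanethioate) | CC(=O)SCCCCCCCCCCCCC(=O)Nc1c(O)cccc1-c1ccnc(C)c1 | target

## Step count and least certain steps

Total step count: 6. Longest linear sequence: 5 steps (steps 1, 3, 4, 5, 6; the branch through steps 2, 3, 4, 5, 6 is equally long).

**Step 4 (key step).** The amidyl radical or the ring A radical cation may couple between molecules at the unblocked C5, or be intercepted by the medium, before the oxygen closes on C1. The pyridinium-substituted ring may also be too electron-poor to oxidise cleanly, so that conversion stalls or oligomers form. Traces of moisture would open the product under the acidic conditions to a more easily oxidised amidophenol, leading to over-oxidation.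

The fallback buys the oxygen with the ring instead of installing it. It sets out from 2 and 5 and returns at 8. Miyaura borylation of 2 (B2pin2, Pd(dppf)Cl2, KOAc, dioxane, 90 °C) should give 2-methyl-4-(4,4,5,5-tetramethyl-1,3,2-dioxaborolan-2-yl)pyridine F1. Suzuki coupling of this boronate with 2-bromo-6-methoxyaniline F2 (Pd(PPh3)4, K2CO3, dioxane/H2O, 90 °C) should give 2-methoxy-6-(2-methylpyridin-4-yl)aniline F3. Acylation of this hindered aniline with 5 (2,6-lutidine, CH2Cl2, 40 °C) should give 13-bromo-N-[2-methoxy-6-(2-methylpyridin-4-yl)phenyl]tridecanamide F4. Ether cleavage with BBr3 (4 equiv, CH2Cl2, −78 °C to rt) then leads to 8. The price is a hindered coupling, a hindered acylation and four steps in place of two.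

**Step 5.** Addition of the nucleophile to the oxazole carbon requires a second positive charge next to the pyridinium ring and may be slow. Forcing the conditions would begin to cleave the anilide and to solvolyse the C13–Br end, so the opening may either stall or overshoot.

The fallback gives up the selective stop. It sets out from 7 and returns at 8. Exhaustive hydrolysis (6 M aq. HBr, reflux) should give 2-amino-3-(2-methylpyridin-4-yl)phenol F5 with release of 4, which is recovered. N-selective acylation of this aminophenol with fresh 5 (CH2Cl2/sat. aq. NaHCO3, 0 °C) then gives 8; the amine of a 2-aminophenol acylates before the phenol, and an O-acyl isomer would migrate to nitrogen. In this variant the anodic step serves as a C–H hydroxylation only.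

**Step 6.** The S-acetyl group may be partly lost by acyl transfer to the phenol or to adventitious base, followed by oxidative coupling of the freed thiol. Alkylation of ring B nitrogen may compete if the displacement is run warm or concentrated.

The fallback inverts the last two steps. It sets out from 7 and returns at 9. Displacement on the benzoxazole with KSC(O)CH3 (DMF, rt), where the phenol is still masked, should give S-{12-[4-(2-methylpyridin-4-yl)-1,3-benzoxazol-2-yl]dodecyl} ethanethioate F6. The oxazole of this thioester is then opened at about pH 1 (0.1 M aq. H2SO4/dioxane, 40 °C), where acid-catalysed thioester hydrolysis, first order in acid, is slow, to give 9.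

## Further compounds

F1 | step 4 | 2-methyl-4-(4,4,5,5-tetramethyl-1,3,2-dioxaborolan-2-yl)pyridine | Cc1cc(B2OC(C)(C)C(C)(C)O2)ccn1
F2 | step 4 | 2-bromo-6-methoxyaniline | COc1cccc(Br)c1N
F3 | step 4 | 2-methoxy-6-(2-methylpyridin-4-yl)aniline | COc1cccc(-c2ccnc(C)c2)c1N
F4 | step 4 | 13-bromo-N-[2-methoxy-6-(2-methylpyridin-4-yl)phenyl]tridecanamide | COc1cccc(-c2ccnc(C)c2)c1NC(=O)CCCCCCCCCCCCBr
F5 | step 5 | 2-amino-3-(2-methylpyridin-4-yl)phenol | Cc1cc(-c2cccc(O)c2N)ccn1
F6 | step 6 | S-{12-[4-(2-methylpyridin-4-yl)-1,3-benzoxazol-2-yl]dodecyl} ethanethioate | CC(=O)SCCCCCCCCCCCCc1nc2c(-c3ccnc(C)c3)cccc2o1
A1 | alternative 1 | 4-(2-azido-3-methoxyphenyl)-2-methylpyridine | COc1cccc(-c2ccnc(C)c2)c1N=[N+]=[N-]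
A2 | alternative 1 | 3-fluoroanisole | COc1cccc(F)c1
A3 | alternative 1 | (2-methylpyridin-4-yl)magnesium bromide | Cc1cc([Mg]Br)ccn1
A4 | alternative 2 | 3-(4-methoxybenzyl)-4-(2-methylpyridin-4-yl)-1,3-benzoxazol-2(3H)-one | Cc1cc(-c2cccc3oc(=O)n(Cc4ccc(OC)cc4)c23)ccn1
A5 | alternative 2 | 2-oxo-2H-pyran-3-yl N-(4-methoxybenzyl)-N-[(2-methylpyridin-4-yl)ethynyl]carbamate | O=C1OC=CC=C1OC(=O)N(Cc1ccc(OC)cc1)C#Cc1ccnc(C)c1
A6 | alternative 3 | N-[2-methoxy-6-(2-methylpyridin-4-yl)phenyl]tridec-12-enamide | COc1cccc(-c2ccnc(C)c2)c1NC(=O)CCCCCCCCCCC=C
A7 | alternative 3 | 2-methoxy-6-(2-methylpyridin-4-yl)benzoyl azide | COc1cccc(-c2ccnc(C)c2)c1C(=O)N=[N+]=[N-]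
A8 | alternative 3 | dodec-11-en-1-ylmagnesium bromide | C=CCCCCCCCCCC[Mg]Br
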